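**Retrosynthetic overview**

1. Target 13 is an aromatic ketone (ring A) and an enolized cyclohexane-1,3,5-trione (ring B) joined by one CH2. The last disconnection is the ring A carbon–CH2 bond, giving phenol 5 (one free ring carbon, between its two OH groups) and Mannich base 11, a latent 6-methylidene trione.
2. Ring B of 11 is cut between the ring carbonyl C1 and the acetyl-bearing C2 (Claisen retron) and between C5 and C6 (crossed Claisen). This gives two fragments of similar size: pyran-2,4-dione 8 (C5, C4, C3, C2 and the acetyl group) and amino ester 9 (C1, C6 and the bridge carbon with its leaving group).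
3. Enabling feature: C2 of ring B lies between the acetyl carbonyl and ring carbonyl C3, so after the C1–C2 cut it is the central carbon of a 1,3-diketone and C1 is an ester carbon. C4 is quaternary (gem-dimethyl) and cannot aromatize, so the C5–C2/acetyl chain can be stored as the temporary enol-lactone ring of 8; its lactone carbon (future C5) acylates C6, and its opening unveils the diketone nucleophile.
4. Ring order: ring A comes with 1 and is only substituted (steps 1–4); the temporary pyranone ring is closed in step 6; in step 7 it opens and ring B closes at C1–C2; step 8 joins the two halves.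

Key step: step 7

Remark: the target has no stereocenter; ring B is written throughout in the enol tautomer of the given structure, the other enol forms being the same compound.

**Route**

Step 1
Reactants: 1 2-methylbenzene-1,3,5-triol
Product: 2 1-(2,4,6-trihydroxy-3-methylphenyl)ethanone
Conditions: AcCl (1.05 equiv), AlCl3 (3.5 equiv), PhNO2–CH2Cl2, 0 → 45 °C; ice/2 M HCl
Reagents that add atoms: acetyl chloride, CC(Cl)=O
Why: Friedel–Crafts acylation; the two free ring carbons of 1 are equivalent by symmetry and the first acyl group deactivates the ring toward a second, so a single C-acetyl ketone should result.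

Step 2
Reactants: 2 1-(2,4,6-trihydroxy-3-methylphenyl)ethanone
Product: 3 1-[4,6-bis(benzyloxy)-2-hydroxy-3-methylphenyl]ethanone
Conditions: BnBr (2.1 equiv), K2CO3 (2.2 equiv), acetone, 23 → 56 °C
Reagents that add atoms: benzyl bromide, BrCc1ccccc1
Why: Williamson ether synthesis; the 4-OH (para to the ketone, not chelated) and the 6-OH are benzylated, while the 2-OH, flanked by the C-methyl and the acetyl group and held in the stronger, buttressed hydrogen bond to the ketone, should stay free.

Step 3
Reactants: 3 1-[4,6-bis(benzyloxy)-2-hydroxy-3-methylphenyl]ethanone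
Product: 4 1-[4,6-bis(benzyloxy)-2-methoxy-3-methylphenyl]ethanone
Conditions: MeI (3 equiv), K2CO3 (3 equiv), DMF, 50 °C
Reagents that add atoms: iodomethane, CI
Why: Williamson O-methylation of the one remaining phenol, which is chelated and hindered and therefore needs the polar solvent, excess MeI and heat, but has no competing OH left.

Step 4
Reactants: 4 1-[4,6-bis(benzyloxy)-2-methoxy-3-methylphenyl]ethanone
Product: 5 1-(4,6-dihydroxy-2-methoxy-3-methylphenyl)ethanone
Conditions: H2 (1 atm), 10% Pd/C, EtOAc–MeOH, 23 °C
Reagents that add atoms: none
Why: Hydrogenolysis of the two benzyl ethers over Pd/C at ambient pressure, conditions under which the aryl ketone (chelated by the freed ortho OH) and the methyl ether are expected to survive.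

Step 5
Reactants: 6 methyl 2,2-dimethyl-3-oxobutanoate
Product: 7 methyl 2,2-dimethyl-3,5-dioxohexanoate
Conditions: LiN(i-Pr)2 (1.1 equiv), THF, −78 °C; then MeC(O)N(OMe)Me (1.2 equiv), −78 → 0 °C; 1 M HCl
Reagents that add atoms: N-methoxy-N-methylacetamide, CC(=O)N(C)OC
Why: Crossed Claisen acylation; 6 can enolize only at its acetyl CH3 (C2 is quaternary), and the Weinreb amide gives a chelated tetrahedral adduct that releases the β-diketone only on acidic work-up, which prevents proton transfer to unreacted enolate and over-acylation.

Step 6
Reactants: 7 methyl 2,2-dimethyl-3,5-dioxohexanoate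
Product: 8 3,3,6-trimethyl-2H-pyran-2,4(3H)-dione
Conditions: TsOH·H2O (5 mol %), toluene, reflux, MeOH removed over 5 Å molecular sieves (Soxhlet)
Reagents that add atoms: none
Why: Acid-catalysed intramolecular transesterification (enol lactonization); the enol OH at C5 of the β-diketone attacks the ester in a 6-exo-trig closure favoured by the gem-dimethyl (Thorpe–Ingold) effect and driven by removal of methanol, in analogy to the lactonization of 3,5-dioxoalkanoates to pyran-2,4-diones.

Step 7
Reactants: 8 3,3,6-trimethyl-2H-pyran-2,4(3H)-dione, 9 methyl 3-(dimethylamino)propanoate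
Product: 11 2-acetyl-6-[(dimethylamino)methyl]-3,5-dihydroxy-4,4-dimethylcyclohexa-2,5-dien-1-one, via acyclic triketo ester 10 (not isolated)
Conditions: 9, LiN(i-Pr)2 (1.05 equiv), THF, −78 °C; then 8, −78 → −20 °C, then 23 → 45 °C; AcOH to pH 6–7, zwitterion collected
Reagents that add atoms: none
Why: Proposed new method: the lithium enolate of 9 adds to the lactone carbonyl of 8 (C2, the acyl carbon of a vinylogous anhydride), the tetrahedral adduct opens by expelling the β-diketone enolate to give 10, and on warming the diketone carbon C6 of 10 attacks the methyl ester carbon C1 and expels methoxide, which forms the bond between the ring carbonyl C1 and the acetyl-bearing C2 of ring B and leaves the stabilized enolate of 11. The closest known reaction types are the crossed Claisen acylation of ester enolates by enol esters, the Claisen (Dieckmann-type) cyclization of 3,5,7-trioxoalkanoates to acylphloroglucinols and the Mg(OMe)2-induced conversion of 4-hydroxy-6-(2-oxopropyl)pyran-2-one into 2,4,6-trihydroxyacetophenone; their union in one flask on a 3,3-dialkylpyran-2,4-dione is not known. Ring B closes in a 6-exo-trig acyl substitution by an enolate carbon (6-enolexo), helped by the gem-dimethyl group. No stereocenter is created in 11, and the one at C2 of 10 is racemic and disappears on enolization. The step needs attack at C2 of 8 and not at C4 or C6, and Claisen instead of aldol closure of 10: the first should follow from the hard lithium enolate at −78 °C meeting the most electrophilic carbonyl (addition to the ketone C4 being reversible), the second from the quaternary carbon, which keeps any aldol adduct from aromatizing so that it reverts, while the acyl substitution is made irreversible by deprotonation of the vinylogous acid 11. One equivalent of base suffices because the methoxide set free ends as methanol.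

Step 8
Reactants: 11 2-acetyl-6-[(dimethylamino)methyl]-3,5-dihydroxy-4,4-dimethylcyclohexa-2,5-dien-1-one, 5 1-(4,6-dihydroxy-2-methoxy-3-methylphenyl)ethanone
Product: 13 2-acetyl-6-[(3-acetyl-2,6-dihydroxy-4-methoxy-5-methylphenyl)methyl]-3,5-dihydroxy-4,4-dimethylcyclohexa-2,5-dien-1-one, via methylidene trione 12 (not isolated)
Conditions: 5 (1.3 equiv), AcOH (2 equiv), 1,4-dioxane, 70 °C, N2
Reagents that add atoms: none
Why: Mannich-base alkylation (elimination–addition); protonated 11 loses dimethylamine to the methylidene trione 12, a strong Michael acceptor, which should be captured by the only unsubstituted and most nucleophilic ring carbon of 5 (between two OH groups) in a Friedel–Crafts-type conjugate addition, the excess of 5 and the acetic acid buffer suppressing self-condensation and base-induced scrambling of the methylene bridge.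

**Compound list**

1 | 2-methylbenzene-1,3,5-triol | Cc1c(O)cc(O)cc1O | starting material
2 | 1-(2,4,6-trihydroxy-3-methylphenyl)ethanone | CC(=O)c1c(O)cc(O)c(C)c1O | intermediate
3 | 1-[4,6-bis(benzyloxy)-2-hydroxy-3-methylphenyl]ethanone | CC(=O)c1c(O)c(C)c(OCc2ccccc2)cc1OCc1ccccc1 | intermediate
4 | 1-[4,6-bis(benzyloxy)-2-methoxy-3-methylphenyl]ethanone | COc1c(C)c(OCc2ccccc2)cc(OCc2ccccc2)c1C(C)=O | intermediate
5 | 1-(4,6-dihydroxy-2-methoxy-3-methylphenyl)ethanone | COc1c(C)c(O)cc(O)c1C(C)=O | intermediate
6 | methyl 2,2-dimethyl-3-oxobutanoate | COC(=O)C(C)(C)C(C)=O | starting material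
7 | methyl 2,2-dimethyl-3,5-dioxohexanoate | COC(=O)C(C)(C)C(=O)CC(C)=O | intermediate
8 | 3,3,6-trimethyl-2H-pyran-2,4(3H)-dione | CC1=CC(=O)C(C)(C)C(=O)O1 | intermediate
9 | methyl 3-(dimethylamino)propanoate | CN(C)CCC(=O)OC | starting material
10 | methyl 2-[(dimethylamino)methyl]-4,4-dimethyl-3,5,7-trioxooctanoate (racemic; formed as its lithium enolate; not isolated) | COC(=O)C(CN(C)C)C(=O)C(C)(C)C(=O)CC(C)=O | intermediate
11 | 2-acetyl-6-[(dimethylamino)methyl]-3,5-dihydroxy-4,4-dimethylcyclohexa-2,5-dien-1-one | CN(C)CC1=C(O)C(C)(C)C(O)=C(C(C)=O)C1=O | intermediate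
12 | 2-acetyl-3-hydroxy-4,4-dimethyl-6-methylidenecyclohex-2-ene-1,5-dione (not isolated) | C=C1C(=O)C(C)(C)C(O)=C(C(C)=O)C1=O | intermediate
13 | 2-acetyl-6-[(3-acetyl-2,6-dihydroxy-4-methoxy-5-methylphenyl)methyl]-3,5-dihydroxy-4,4-dimethylcyclohexa-2,5-dien-1-one | COc1c(C)c(O)c(CC2=C(O)C(C)(C)C(O)=C(C(C)=O)C2=O)c(O)c1C(C)=O | target

**Step count and risks**

Total step count: 8.
Longest linear sequence: 5 steps (steps 1–4, then step 8); the ring B branch is 4 steps (steps 5–7, then step 8).

Steps most likely to fail:

Step 7 (Proposed new method). The ester enolate may remove a proton from the 6-methyl group of 8 or add in conjugate fashion at C6 instead of substituting at the lactone carbonyl, and 10 may close by aldol addition instead of Claisen condensation. The fallback sets out from compound 2 and comes back at compound 11. Compound 2 is C-methylated at its methyl-bearing ring carbon (MeI, NaOMe, MeOH, 0 → 23 °C), the classical dearomatizing gem-dimethylation of acylphloroglucinols, to give 2-acetyl-3,5-dihydroxy-4,4-dimethylcyclohexa-2,5-dien-1-one F1. Its only ring C–H is then aminomethylated with dimethylmethylideneammonium iodide (CH2Cl2, 23 °C; neutralization), which gives 11. Ring B then comes from the aromatic ring of 2 and not from a Claisen closure.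

Step 8. The Mannich base may fragment by retro-Mannich loss of its aminomethyl group and the halves may self-condense to symmetrical methylene-bridged dimers, or the bridge may scramble once formed. The fallback sets out from compounds 5 and 2 and comes back at target 13. Compound 5 is formylated at its only free ring carbon (Cl2CHOMe, TiCl4, CH2Cl2, 0 °C; aqueous HCl; Rieche formylation) to 3-acetyl-2,6-dihydroxy-4-methoxy-5-methylbenzaldehyde F2. This is combined with 2-acetyl-3,5-dihydroxy-4,4-dimethylcyclohexa-2,5-dien-1-one F1 (made from 2 as above), diethyl 2,6-dimethyl-1,4-dihydropyridine-3,5-dicarboxylate and catalytic L-proline (CH2Cl2, 23 °C). Knoevenagel condensation gives 2-acetyl-6-[(3-acetyl-2,6-dihydroxy-4-methoxy-5-methylphenyl)methylidene]-3-hydroxy-4,4-dimethylcyclohex-2-ene-1,5-dione F3 (not isolated), which is reduced in the same flask by hydride transfer to 13. Cross-selectivity is built in, because only the aromatic partner carries the electrophilic carbon and only F1 a nucleophilic C–H.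

Step 6. Lactonization may stop short because the equilibrium favours the open methyl ester, or the acid may cleave the non-enolizable 1,3-dicarbonyl unit by a retro-Claisen path. The fallback sets out from compound 7 and comes back at compound 8. The methyl ester is cleaved by SN2 dealkylation (LiI, EtOAc, reflux; cold dilute HCl) to 2,2-dimethyl-3,5-dioxohexanoic acid F4. This is cyclodehydrated at once through its mixed anhydride ((CF3CO)2O, CH2Cl2, 0 °C), the known closure of 3,5-dioxo acids to pyranones, to give 8 irreversibly.

Further compounds
F1 | step 7 | 2-acetyl-3,5-dihydroxy-4,4-dimethylcyclohexa-2,5-dien-1-one | CC(=O)C1=C(O)C(C)(C)C(O)=CC1=O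
F2 | step 8 | 3-acetyl-2,6-dihydroxy-4-methoxy-5-methylbenzaldehyde | COc1c(C)c(O)c(C=O)c(O)c1C(C)=O
F3 | step 8 | 2-acetyl-6-[(3-acetyl-2,6-dihydroxy-4-methoxy-5-methylphenyl)methylidene]-3-hydroxy-4,4-dimethylcyclohex-2-ene-1,5-dione (alkene geometry not defined; not isolated) | COc1c(C)c(O)c(C=C2C(=O)C(C)(C)C(O)=C(C(C)=O)C2=O)c(O)c1C(C)=O
F4 | step 6 | 2,2-dimethyl-3,5-dioxohexanoic acid | CC(=O)CC(=O)C(C)(C)C(O)=O
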